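**Plan**

- Retrosynthesis: after removal of two MOM ethers, the C4–C4a and O1–C8a bonds of ring C are cut together, giving 3,5-bis(methoxymethoxy)benzyne (ring A) and an (S)-3-aryl-3-hydroxypropanamide. The amide is cut at C3–C4 (Claisen) to a 7-prenylbenzofuran-5-carboxylate, then at the aryl–prenyl bond and at the furan ring.
- Forward: the furan ring is built onto a bromophenol ester, then Stille prenylation, crossed Claisen condensation and asymmetric reduction; ring C is then closed on the aryne (ring A arrives whole), followed by deprotection. The aryne precursor is made in parallel from resorcinol.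
- Enabling feature: in ring A the ether oxygen O1 (on C8a) and the carbonyl carbon C4 (on C4a) sit on neighbouring carbons, and C4a is flanked by the C5 oxygen. A C4a≡C8a aryne therefore takes the alkoxide at C8a and the acyl carbon at C4a.
- Stereochemistry: the single stereocentre C2 (S) is set by catalytic asymmetric transfer hydrogenation of the β-keto amide and carried through with retention, since its C–O bond is never broken.

Key step: step 10

Remark on the chemistry: the (S,S)-configured catalyst of step 5 is assumed to give the S carbinol, as it does with simple aryl ketones; if the sense were opposite, the (R,R) catalyst would be used.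

**Route**

Step 1
Reactants: 1 methyl 3-bromo-4-hydroxybenzoate; 2 2-bromo-1,1-diethoxyethane
Product: 3 methyl 3-bromo-4-(2,2-diethoxyethoxy)benzoate
Conditions: K2CO3, DMF, 120 °C
Reagents that add atoms: none
Why: Williamson ether synthesis, in which the acidic phenol is alkylated by the primary bromide while ester and acetal are stable to carbonate.

Step 2
Reactants: 3 methyl 3-bromo-4-(2,2-diethoxyethoxy)benzoate
Product: 4 methyl 7-bromo-1-benzofuran-5-carboxylate
Conditions: polyphosphoric acid, toluene, 110 °C
Reagents that add atoms: none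
Why: Acid-mediated cyclodehydration (ionisation of the acetal, intramolecular Friedel–Crafts attack at the only free carbon ortho to the ether oxygen, loss of ethanol) should give the aromatic furan ring, bromine blocking the other ortho carbon.

Step 3
Reactants: 4 methyl 7-bromo-1-benzofuran-5-carboxylate; 5 tributyl(3-methylbut-2-en-1-yl)stannane
Product: 6 methyl 7-(3-methylbut-2-en-1-yl)-1-benzofuran-5-carboxylate
Conditions: Pd(PPh3)4 (5 mol%), DMF, 100 °C
Reagents that add atoms: none
Why: Migita–Kosugi–Stille coupling with zerovalent palladium, in which reductive elimination at the unsubstituted terminus of the prenyl ligand should give the linear prenyl arene under neutral conditions that spare ester and furan.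

Step 4
Reactants: 6 methyl 7-(3-methylbut-2-en-1-yl)-1-benzofuran-5-carboxylate; 7 N,N-dimethylacetamide
Product: 9 N,N-dimethyl-3-[7-(3-methylbut-2-en-1-yl)-1-benzofuran-5-yl]-3-oxopropanamide, via lithium enolate of N,N-dimethylacetamide 8 (not isolated)
Conditions: LiN(i-Pr)2 (2.2 equiv), 7 (2.3 equiv), THF, −78 °C; then 6, −78 to 0 °C; 1 M aq. HCl
Reagents that add atoms: none
Why: Crossed Claisen condensation, in which the non-enolisable aryl ester acylates the amide enolate and the second equivalent of enolate deprotonates the β-keto amide so that no further addition occurs.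

Step 5
Reactants: 9 N,N-dimethyl-3-[7-(3-methylbut-2-en-1-yl)-1-benzofuran-5-yl]-3-oxopropanamide
Product: 10 (3S)-3-hydroxy-N,N-dimethyl-3-[7-(3-methylbut-2-en-1-yl)-1-benzofuran-5-yl]propanamide
Conditions: RuCl[(S,S)-TsDPEN](p-cymene) (1 mol%), HCO2H/Et3N (5:2), CH2Cl2, 30 °C
Reagents that add atoms: none
Why: Noyori–Ikariya asymmetric transfer hydrogenation, in which the chiral diamine ligand directs hydride to one face of the aryl ketone through the usual CH–π-stabilised transition state to set C2 as S, while the isolated prenyl alkene and the benzofuran are inert to this outer-sphere hydride transfer.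

Step 6
Reactants: 11 resorcinol
Product: 12 1,3-bis(methoxymethoxy)benzene
Conditions: MeOCH2Cl, i-Pr2NEt, CH2Cl2, 0 °C to rt
Reagents that add atoms: chloromethyl methyl ether, COCCl
Why: Acetal protection of both phenols gives ethers that are stable to every later anionic step and removable with mild acid at the end.

Step 7
Reactants: 12 1,3-bis(methoxymethoxy)benzene
Product: 14 3,5-bis(methoxymethoxy)phenol, via pinacol arylboronate 13 (not isolated)
Conditions: [Ir(OMe)(cod)]2 (1.5 mol%), 4,4'-di-tert-butyl-2,2'-bipyridine (3 mol%), B2pin2 (0.55 equiv), THF, 80 °C; then 30% aq. H2O2, aq. NaOH, 0 °C to rt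
Reagents that add atoms: bis(pinacolato)diboron, CC1(C)OB(OC1(C)C)B1OC(C)(C)C(C)(C)O1 (boron of 13 only); hydrogen peroxide, OO
Why: Iridium-catalysed C–H borylation is governed by sterics, so only the C–H with no ortho neighbour (C5) should react, and basic peroxide oxidation of the C–B bond then gives the phenol without touching the acetals.

Step 8
Reactants: 14 3,5-bis(methoxymethoxy)phenol
Product: 15 2-bromo-3,5-bis(methoxymethoxy)phenol
Conditions: NBS (1.0 equiv), i-Pr2NH (10 mol%), CH2Cl2, −78 to 0 °C
Reagents that add atoms: N-bromosuccinimide, O=C1CCC(=O)N1Br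
Why: Amine-catalysed ortho-selective electrophilic bromination, in which the N-bromoamine hydrogen-bonded to the phenol delivers bromine to one of the two equivalent ortho carbons in preference to the para carbon crowded by two acetal ethers.

Step 9
Reactants: 15 2-bromo-3,5-bis(methoxymethoxy)phenol
Product: 18 3,5-bis(methoxymethoxy)-2-(trimethylsilyl)phenyl trifluoromethanesulfonate, via O-trimethylsilyl ether 16 (not isolated), via lithium 2-silylphenoxide 17 (not isolated)
Conditions: (Me3Si)2NH, THF, 65 °C, then evaporation; n-BuLi, THF, −78 °C; PhNTf2, −78 °C to rt; aq. NH4Cl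
Reagents that add atoms: hexamethyldisilazane, C[Si](C)(C)N[Si](C)(C)C; N-phenylbis(trifluoromethanesulfonimide), O=S(=O)(C(F)(F)F)N(c1ccccc1)S(=O)(=O)C(F)(F)F
Why: O-silylation followed by bromine–lithium exchange triggers the 1,3-migration of silicon from oxygen to carbon (retro-Brook rearrangement), and the resulting phenoxide is triflated by the mild PhNTf2, which should spare the acetals.

Step 10
Reactants: 10 (3S)-3-hydroxy-N,N-dimethyl-3-[7-(3-methylbut-2-en-1-yl)-1-benzofuran-5-yl]propanamide; 18 3,5-bis(methoxymethoxy)-2-(trimethylsilyl)phenyl trifluoromethanesulfonate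
Product: 23 (2S)-5,7-bis(methoxymethoxy)-2-[7-(3-methylbut-2-en-1-yl)-1-benzofuran-5-yl]-2,3-dihydro-4H-chromen-4-one, via potassium alkoxide of the hydroxy amide 19 (not isolated), via 3,5-bis(methoxymethoxy)benzyne 20 (not isolated), via ortho-aryloxy aryl anion 21 (not isolated), via cyclic hemiaminal alkoxide 22 (not isolated)
Conditions: KH (1.0 equiv), THF, 0 °C; then 18 (1.5 equiv, slow addition), KF (3 equiv), 18-crown-6 (3 equiv), THF, 0 °C to rt; then 1 M aq. HCl, 0 °C
Reagents that add atoms: none
Why: Proposed new method: fluoride removes the silyl group of 18 and triflate leaves to give aryne 20; the proton-free alkoxide 19 adds to the aryne carbon remote from the neighbouring acetal ether (the future C8a), because that carbon is the more distorted and electrophilic one and the charge then develops on the carbon flanked by the inductively withdrawing C–O bond (the future C4a), and aryl anion 21 attacks the tethered dimethylamide carbonyl to form the C4–C4a bond. The closest known reaction types are the annulation of arynes with salicylate esters to xanthones (phenoxide addition, then acylation of the aryl anion by the ester) and aryne insertions into amide N–C(=O) bonds; new here is an aliphatic secondary alkoxide that carries an enolisable amide. Ring C, the only ring formed, closes in the 6-exo-trig mode. No stereocentre is created in the product: C2 comes unchanged from 10 because its C–O bond is never broken, and the hemiaminal carbon of 22 ceases to be stereogenic on hydrolysis. The step needs three selectivities: regioselective addition to the aryne (secured by the C5 oxygen beside the triple bond, the C7 oxygen being meta to the site of attack); carbonyl attack of 21 in preference to protonation (secured by pre-forming the alkoxide with KH so that no O–H is present, by THF in place of acetonitrile, and by the low acidity of amide α-hydrogens); and stereochemical integrity (a tertiary amide suppresses retro-aldol cleavage of 19, and amide ion is so poor a leaving group that 22 should persist and release the ketone only in the acidic quench, away from base-induced ring opening to the chalcone).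

Step 11
Reactants: 23 (2S)-5,7-bis(methoxymethoxy)-2-[7-(3-methylbut-2-en-1-yl)-1-benzofuran-5-yl]-2,3-dihydro-4H-chromen-4-one
Product: 24 (2S)-5,7-dihydroxy-2-[7-(3-methylbut-2-en-1-yl)-1-benzofuran-5-yl]-2,3-dihydro-4H-chromen-4-one
Conditions: HCl (1 M), MeOH, 40 °C
Reagents that add atoms: none
Why: Acid-catalysed transacetalisation removes both MOM ethers under conditions standard for prenylated flavanones, which should leave the prenyl alkene, the benzofuran and the base-labile (but acid-stable) C2 stereocentre untouched.

**Compound list**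

1 | methyl 3-bromo-4-hydroxybenzoate | COC(=O)c1ccc(O)c(Br)c1 | starting material
2 | 2-bromo-1,1-diethoxyethane | CCOC(CBr)OCC | starting material
3 | methyl 3-bromo-4-(2,2-diethoxyethoxy)benzoate | CCOC(COc1ccc(C(=O)OC)cc1Br)OCC | intermediate
4 | methyl 7-bromo-1-benzofuran-5-carboxylate | COC(=O)c1cc(Br)c2occc2c1 | intermediate
5 | tributyl(3-methylbut-2-en-1-yl)stannane | CCCC[Sn](CCCC)(CCCC)CC=C(C)C | starting material
6 | methyl 7-(3-methylbut-2-en-1-yl)-1-benzofuran-5-carboxylate | COC(=O)c1cc(CC=C(C)C)c2occc2c1 | intermediate
7 | N,N-dimethylacetamide | CC(=O)N(C)C | starting material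
8 | lithium enolate of N,N-dimethylacetamide | C=C([O-])N(C)C.[Li+] | intermediate (not isolated)
9 | N,N-dimethyl-3-[7-(3-methylbut-2-en-1-yl)-1-benzofuran-5-yl]-3-oxopropanamide | CN(C)C(=O)CC(=O)c1cc(CC=C(C)C)c2occc2c1 | intermediate
10 | (3S)-3-hydroxy-N,N-dimethyl-3-[7-(3-methylbut-2-en-1-yl)-1-benzofuran-5-yl]propanamide | CN(C)C(=O)C[C@H](O)c1cc(CC=C(C)C)c2occc2c1 | intermediate
11 | resorcinol (benzene-1,3-diol) | Oc1cccc(O)c1 | starting material
12 | 1,3-bis(methoxymethoxy)benzene | COCOc1cccc(OCOC)c1 | intermediate
13 | 2-[3,5-bis(methoxymethoxy)phenyl]-4,4,5,5-tetramethyl-1,3,2-dioxaborolane | COCOc1cc(OCOC)cc(B2OC(C)(C)C(C)(C)O2)c1 | intermediate (not isolated)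
14 | 3,5-bis(methoxymethoxy)phenol | COCOc1cc(O)cc(OCOC)c1 | intermediate
15 | 2-bromo-3,5-bis(methoxymethoxy)phenol | COCOc1cc(O)c(Br)c(OCOC)c1 | intermediate
16 | [2-bromo-3,5-bis(methoxymethoxy)phenoxy]trimethylsilane | COCOc1cc(O[Si](C)(C)C)c(Br)c(OCOC)c1 | intermediate (not isolated)
17 | lithium 3,5-bis(methoxymethoxy)-2-(trimethylsilyl)phenoxide | COCOc1cc([O-])c([Si](C)(C)C)c(OCOC)c1.[Li+] | intermediate (not isolated)
18 | 3,5-bis(methoxymethoxy)-2-(trimethylsilyl)phenyl trifluoromethanesulfonate | COCOc1cc(OS(=O)(=O)C(F)(F)F)c([Si](C)(C)C)c(OCOC)c1 | intermediate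
19 | potassium (1S)-3-(dimethylamino)-1-[7-(3-methylbut-2-en-1-yl)-1-benzofuran-5-yl]-3-oxopropan-1-olate | CN(C)C(=O)C[C@H]([O-])c1cc(CC=C(C)C)c2occc2c1.[K+] | intermediate (not isolated)
20 | 3,5-bis(methoxymethoxy)benzyne | COCOC1=CC(OCOC)=CC#C1 | intermediate (not isolated)
21 | potassium 2-{(1S)-3-(dimethylamino)-1-[7-(3-methylbut-2-en-1-yl)-1-benzofuran-5-yl]-3-oxopropoxy}-4,6-bis(methoxymethoxy)benzenide | CN(C)C(=O)C[C@H](Oc1cc(OCOC)cc(OCOC)[c-]1)c1cc(CC=C(C)C)c2occc2c1.[K+] | intermediate (not isolated)
22 | potassium (2S)-4-(dimethylamino)-5,7-bis(methoxymethoxy)-2-[7-(3-methylbut-2-en-1-yl)-1-benzofuran-5-yl]-3,4-dihydro-2H-chromen-4-olate (both configurations at C4) | CN(C)C1([O-])C[C@@H](c2cc(CC=C(C)C)c3occc3c2)Oc2cc(OCOC)cc(OCOC)c12.[K+] | intermediate (not isolated)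
23 | (2S)-5,7-bis(methoxymethoxy)-2-[7-(3-methylbut-2-en-1-yl)-1-benzofuran-5-yl]-2,3-dihydro-4H-chromen-4-one | O=C1C[C@@H](c2cc(CC=C(C)C)c3occc3c2)Oc2cc(OCOC)cc(OCOC)c12 | intermediate
24 | (2S)-5,7-dihydroxy-2-[7-(3-methylbut-2-en-1-yl)-1-benzofuran-5-yl]-2,3-dihydro-4H-chromen-4-one | O=C1C[C@@H](c2cc(CC=C(C)C)c3occc3c2)Oc2cc(O)cc(O)c12 | target

**Summary**

Total step count: 11. Longest linear sequence: 7 steps (steps 1–5, 10, 11); the aryne precursor branch is steps 6–9.

**Steps most likely to fail**

1. Step 10. The aryl anion may be quenched before it acylates, either by intramolecular proton transfer from the amide α-methylene (followed by β-elimination of the aryloxide) or by adventitious proton sources. Configuration could also erode if the hemiaminal collapsed to the ketone in the basic medium. The fallback sets out from 10 and 18 and returns at 23, dividing the event into two known reactions. The aryne is generated under neutral conditions (CsF, MeCN, rt, no KH), where the known O–H insertion of an alcohol into an aryne should give, with retention, the aryl ether (3S)-3-[3,5-bis(methoxymethoxy)phenoxy]-N,N-dimethyl-3-[7-(3-methylbut-2-en-1-yl)-1-benzofuran-5-yl]propanamide F1. Electrophilic activation of the tertiary amide (Tf2O, 2-chloropyridine, CH2Cl2, −78 to 0 °C) then closes the same bond by an intramolecular Vilsmeier–Haack-type Friedel–Crafts reaction at either of the two equivalent carbons ortho to the ether oxygen. This gives the cyclic iminium salt (2S)-N,N-dimethyl-5,7-bis(methoxymethoxy)-2-[7-(3-methylbut-2-en-1-yl)-1-benzofuran-5-yl]-2,3-dihydrochromen-4-iminium trifluoromethanesulfonate F2, which aqueous NaHCO3 should hydrolyse to 23.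

2. Step 8. Regiocontrol may be lost through bromination para to the free hydroxyl, between the two acetal ethers. The fallback sets out from 14 and returns at 18, replacing electrophilic substitution by directed metalation. Carbamoylation (Et2NCOCl, NaH, THF) gives 3,5-bis(methoxymethoxy)phenyl N,N-diethylcarbamate F3. Directed ortho-metalation (s-BuLi, TMEDA, THF, −78 °C, then Me3SiCl) should place silicon between the carbamate, the strongest of the three directing groups, and an acetal ether, at one of two equivalent sites, giving 3,5-bis(methoxymethoxy)-2-(trimethylsilyl)phenyl N,N-diethylcarbamate F4. Reductive removal of the carbamate (LiAlH4, THF, 0 °C to rt) frees 3,5-bis(methoxymethoxy)-2-(trimethylsilyl)phenol F5, and triflation (NaH, PhNTf2, THF) gives 18.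

3. Step 2. Ring closure onto an arene deactivated by the ester and bromine may be slow, allowing oligomerisation of the oxocarbenium ion and acid cleavage of the ester to compete. The fallback sets out from 1 and returns at 4, building the furan by alkyne annulation. Iodination ortho to the hydroxyl (N-iodosuccinimide, MeCN) gives methyl 3-bromo-4-hydroxy-5-iodobenzoate F6. Sonogashira coupling with ethynyltrimethylsilane at the C–I bond (PdCl2(PPh3)2, CuI, Et3N, DMF, 70 °C) gives methyl 3-bromo-4-hydroxy-5-[(trimethylsilyl)ethynyl]benzoate F7. This should cycloisomerise in the same flask (5-endo-dig attack of the phenoxide on the copper-activated alkyne) to methyl 7-bromo-2-(trimethylsilyl)-1-benzofuran-5-carboxylate F8. Bu4NF in THF removes the silyl group and gives 4.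

**Further compounds**

F1 | step 10 | (3S)-3-[3,5-bis(methoxymethoxy)phenoxy]-N,N-dimethyl-3-[7-(3-methylbut-2-en-1-yl)-1-benzofuran-5-yl]propanamide | CN(C)C(=O)C[C@H](Oc1cc(OCOC)cc(OCOC)c1)c1cc(CC=C(C)C)c2occc2c1
F2 | step 10 | (2S)-N,N-dimethyl-5,7-bis(methoxymethoxy)-2-[7-(3-methylbut-2-en-1-yl)-1-benzofuran-5-yl]-2,3-dihydrochromen-4-iminium trifluoromethanesulfonate | C[N+](C)=C1C[C@@H](c2cc(CC=C(C)C)c3occc3c2)Oc2cc(OCOC)cc(OCOC)c12.[O-]S(=O)(=O)C(F)(F)F
F3 | step 8 | 3,5-bis(methoxymethoxy)phenyl N,N-diethylcarbamate | CCN(CC)C(=O)Oc1cc(OCOC)cc(OCOC)c1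
F4 | step 8 | 3,5-bis(methoxymethoxy)-2-(trimethylsilyl)phenyl N,N-diethylcarbamate | CCN(CC)C(=O)Oc1cc(OCOC)cc(OCOC)c1[Si](C)(C)C
F5 | step 8 | 3,5-bis(methoxymethoxy)-2-(trimethylsilyl)phenol | COCOc1cc(O)c([Si](C)(C)C)c(OCOC)c1
F6 | step 2 | methyl 3-bromo-4-hydroxy-5-iodobenzoate | COC(=O)c1cc(Br)c(O)c(I)c1
F7 | step 2 | methyl 3-bromo-4-hydroxy-5-[(trimethylsilyl)ethynyl]benzoate | COC(=O)c1cc(Br)c(O)c(C#C[Si](C)(C)C)c1
F8 | step 2 | methyl 7-bromo-2-(trimethylsilyl)-1-benzofuran-5-carboxylate | COC(=O)c1cc(Br)c2oc([Si](C)(C)C)cc2c1
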